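**Plan**
- Retrosynthesis: the C4–C4a aryl ketone bond of ring C is cut first. Ring A is then taken apart at C5–C6, C7–C8 and C4a–C5 into a geranyl ynol silyl ether and a 3-alkoxycyclobutenone. The C2–O1 ether bond, the C2–C3 bond and the geranyl–alkyne bond follow.
- Forward: ring B is bought. C2–C3 (Claisen condensation), the C2 carbinol (hydrogenation) and C2–O1 (Mitsunobu etherification of cyclobutane-1,3-dione) are made on it. Ring A is then built by benzannulation, ring C is closed last by acylation, and the four silyl ethers are removed.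
- Enabling feature: ring A is a benzene with oxygens on C5, C7 and C8a, geranyl on C6 between the C5 and C7 oxygens and para to C8a, and only hydrogen or acyl on C8 and C4a. This is the OH, alkyl, OSi, H, O-alkyl, H sequence that a (2-alkoxyvinyl)ketene and a silyloxyalkyne deliver. Once O5 is silylated, C4a and C8 are equivalent, so closure of ring C has no regiochemical choice.
- Stereochemistry: C2 comes from hydrogenation of the keto ester with RuCl2[(S)-BINAP] to the (R)-carbinol, which the Mitsunobu step inverts to (S). The E-alkene is carried unchanged from geranyl bromide.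

Key step: step 8

Assumption: the facial sense of the RuCl2[BINAP] hydrogenation is taken to follow that of simple aroylacetates, where the (S)-ligand gives the (R)-carbinol.
Abbreviations: TIPS = triisopropylsilyl; geranyl = (2E)-3,7-dimethylocta-2,6-dien-1-yl; flavanone locants are used for ring atoms throughout.

**Route**

Step 1
Reactants: 1 geranyl bromide
Product: 2 (4E)-5,9-dimethyldeca-4,8-dien-1-yne
Conditions: HC≡CMgBr (1.5 equiv), CuBr·SMe2 (5 mol%), THF, 0 °C to rt
Reagents that add atoms: ethynylmagnesium bromide, C#C[Mg]Br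
Why: Copper-catalysed cross-coupling of a primary allylic bromide with an alkynyl Grignard reagent should proceed by direct substitution at the primary carbon without touching the E-trisubstituted alkene, giving the skipped enyne.

Step 2
Reactants: 2 (4E)-5,9-dimethyldeca-4,8-dien-1-yne
Product: 5 (4E)-5,9-dimethyl-1-(triisopropylsilyloxy)deca-4,8-dien-1-yne, via lithium acetylide 3 (not isolated), via lithium ynolate 4 (not isolated)
Conditions: LiN(SiMe3)2, THF, −78 °C; t-BuOOLi (from t-BuOOH and LiN(SiMe3)2), −78 to 0 °C; TIPSOTf, −78 to 0 °C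
Reagents that add atoms: tert-butyl hydroperoxide, CC(C)(C)OO; triisopropylsilyl trifluoromethanesulfonate, CC(C)[Si](OS(=O)(=O)C(F)(F)F)(C(C)C)C(C)C
Why: Oxygen transfer from lithium tert-butyl peroxide to the alkynyllithium (electrophilic oxidation of an acetylide to an ynolate) followed by O-silylation with the bulky silyl triflate is the established route to triisopropylsilyloxyalkynes, and the amide base is too weak to remove the allylic-propargylic hydrogens.

Step 3
Reactants: 6 methyl 3,5-dihydroxybenzoate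
Product: 7 methyl 3,5-bis(triisopropylsilyloxy)benzoate
Conditions: TIPSCl (2.4 equiv), imidazole, DMF, rt
Reagents that add atoms: triisopropylsilyl chloride, CC(C)[Si](Cl)(C(C)C)C(C)C
Why: Routine silylation of phenols with a silyl chloride and imidazole gives ethers robust enough for every later step and removable together at the end.

Step 4
Reactants: 7 methyl 3,5-bis(triisopropylsilyloxy)benzoate
Product: 8 methyl 3-[3,5-bis(triisopropylsilyloxy)phenyl]-3-oxopropanoate
Conditions: MeOAc, LiN(i-Pr)2 (3 equiv each), THF, −78 to −30 °C; aq. NH4Cl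
Reagents that add atoms: methyl acetate, CC(=O)OC
Why: Crossed Claisen condensation, in which the lithium enolate of methyl acetate adds to the aryl ester and excess base removes the product as its enolate, should give the keto ester while the aryl silyl ethers tolerate the amide base at low temperature.

Step 5
Reactants: 8 methyl 3-[3,5-bis(triisopropylsilyloxy)phenyl]-3-oxopropanoate
Product: 9 methyl (3R)-3-[3,5-bis(triisopropylsilyloxy)phenyl]-3-hydroxypropanoate
Conditions: H2 (10 atm), RuCl2[(S)-BINAP] (1 mol%), MeOH, 50 °C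
Reagents that add atoms: none
Why: Noyori asymmetric hydrogenation of a beta-keto ester, in which the substrate chelates ruthenium through both carbonyl oxygens and the (S)-BINAP ligand directs hydride to the face that gives the (R)-carbinol, should set the C2 centre with high enantiomeric purity.

Step 6
Reactants: 10 3-ethoxycyclobut-2-en-1-one
Product: 11 cyclobutane-1,3-dione (reacting as its enol 3-hydroxycyclobut-2-en-1-one)
Conditions: 1 M aq. HCl, 0 °C to rt; freeze-drying; used at once
Reagents that add atoms: water, O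
Why: Acid hydrolysis of the vinylogous ester (enol ether hydrolysis) should liberate the strongly acidic dione, which is used fresh because it oligomerises on standing.

Step 7
Reactants: 9 methyl (3R)-3-[3,5-bis(triisopropylsilyloxy)phenyl]-3-hydroxypropanoate; 11 cyclobutane-1,3-dione
Product: 12 methyl (3S)-3-[3,5-bis(triisopropylsilyloxy)phenyl]-3-[(3-oxocyclobut-1-en-1-yl)oxy]propanoate
Conditions: Ph3P, DIAD, THF, 0 °C to rt
Reagents that add atoms: none
Why: In this Mitsunobu reaction the vinylogous acid protonates the betaine and its enolate oxygen displaces the alkoxyphosphonium group by SN2 with inversion, as cyclic 1,3-dione enols do, so the (R)-carbinol should become the (S)-enol ether; the meta-oxygenated ring B does not stabilise a benzylic cation, so ionisation should not erode the configuration.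

Step 8
Reactants: 12 methyl (3S)-3-[3,5-bis(triisopropylsilyloxy)phenyl]-3-[(3-oxocyclobut-1-en-1-yl)oxy]propanoate; 5 (4E)-5,9-dimethyl-1-(triisopropylsilyloxy)deca-4,8-dien-1-yne
Product: 17 methyl (3S)-3-[3,5-bis(triisopropylsilyloxy)phenyl]-3-[4-geranyl-3-hydroxy-5-(triisopropylsilyloxy)phenoxy]propanoate, via vinylketene 13 (not isolated), via vinylcyclobutenone 14 (not isolated), via dienylketene 15 (not isolated), via cyclohexadienone 16 (not isolated)
Conditions: 5 (2 equiv), toluene (0.3 M), 80 °C then 110 °C, sealed tube, argon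
Reagents that add atoms: none
Why: Heat opens cyclobutenone 12 by four-electron electrocyclic cleavage to the (2-alkoxyvinyl)ketene 13, whose carbonyl carbon is attacked by the nucleophilic, geranyl-bearing carbon of ynol ether 5 while its alpha carbon bonds to the silyloxy carbon, a [2+2] addition that forms the future C5–C6 and C7–C8 bonds and gives vinylcyclobutenone 14. A second four-electron opening gives dienylketene 15, which closes ring A by a thermal six-electron disrotatory electrocyclisation between the ketene carbon and the terminal methylene (future C5–C4a), and cyclohexadienone 16 tautomerises to phenol 17. The closest known reaction is the Danheiser benzannulation of cyclobutenones with triisopropylsilyloxyalkynes to 2-alkylresorcinol monosilyl ethers; an alkoxy group at C3 of the cyclobutenone is a less explored variation, and its vinylogous ester resonance may raise the temperature needed for the first ring opening. No stereocentre is formed, and the neutral, base-free medium should leave the C2 ether centre, the beta-oxy ester and the geranyl alkenes untouched. The only selectivity needed is the orientation of ketene and alkyne, which the oxygen-induced polarisation of the ynol ether secures, so the substituents must come out in the order OH, geranyl, OTIPS, H, O-alkyl, H. Excess alkyne is used so that the [2+2] addition outruns capture of 13 by the product phenol.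

Step 9
Reactants: 17 methyl (3S)-3-[3,5-bis(triisopropylsilyloxy)phenyl]-3-[4-geranyl-3-hydroxy-5-(triisopropylsilyloxy)phenoxy]propanoate
Product: 18 methyl (3S)-3-[3,5-bis(triisopropylsilyloxy)phenyl]-3-[4-geranyl-3,5-bis(triisopropylsilyloxy)phenoxy]propanoate
Conditions: TIPSOTf, 2,6-lutidine, CH2Cl2, 0 °C
Reagents that add atoms: triisopropylsilyl trifluoromethanesulfonate, CC(C)[Si](OS(=O)(=O)C(F)(F)F)(C(C)C)C(C)C
Why: Silylation of the single free phenol with a silyl triflate and a hindered pyridine base is routine; it makes C4a and C8 equivalent and removes the ortho-geranyl phenol that could close to a chroman or be O-acylated under the conditions of step 11.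

Step 10
Reactants: 18 methyl (3S)-3-[3,5-bis(triisopropylsilyloxy)phenyl]-3-[4-geranyl-3,5-bis(triisopropylsilyloxy)phenoxy]propanoate
Product: 20 (3S)-3-[3,5-bis(triisopropylsilyloxy)phenyl]-3-[4-geranyl-3,5-bis(triisopropylsilyloxy)phenoxy]propanoic acid, via trimethylstannyl ester 19 (not isolated)
Conditions: Me3SnOH (5 equiv), ClCH2CH2Cl, 80 °C; cold 0.1 M aq. HCl wash
Reagents that add atoms: trimethyltin hydroxide, C[Sn](C)(C)O
Why: Trimethyltin hydroxide cleaves methyl esters by acyl–oxygen substitution under nearly neutral conditions, which should spare the aryl silyl ethers and avoid the beta-elimination of the aryloxy group that an alkali hydroxide could cause.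

Step 11
Reactants: 20 (3S)-3-[3,5-bis(triisopropylsilyloxy)phenyl]-3-[4-geranyl-3,5-bis(triisopropylsilyloxy)phenoxy]propanoic acid
Product: 22 (2S)-2-[3,5-bis(triisopropylsilyloxy)phenyl]-6-geranyl-5,7-bis(triisopropylsilyloxy)chroman-4-one, via mixed anhydride 21 (not isolated)
Conditions: (CF3CO)2O (2.5 equiv), CH2Cl2 (0.05 M), 0 °C; cold aq. NaHCO3
Reagents that add atoms: none
Why: The mixed trifluoroacetic anhydride should be electrophilic enough for an intramolecular Friedel–Crafts acylation of the phloroglucinol-type ring A without a Lewis acid; six-membered closure at C4a (equivalent to C8) should outrun five-membered closure onto ring B, and the C2–O1 bond, which no ortho or para donor activates, should not ionise.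

Step 12
Reactants: 22 (2S)-2-[3,5-bis(triisopropylsilyloxy)phenyl]-6-geranyl-5,7-bis(triisopropylsilyloxy)chroman-4-one
Product: 23 schizolaenone C
Conditions: Et3N·3HF (excess), THF, rt to 40 °C
Reagents that add atoms: none
Why: Fluoride cleaves all four aryl silyl ethers, and the slightly acidic amine hydrofluoride avoids the phenoxide-induced opening of ring C to the chalcone that would racemise C2, while leaving the geranyl chain intact.

**Compound list**
1 | geranyl bromide | CC(C)=CCC/C(C)=C/CBr | starting material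
2 | (4E)-5,9-dimethyldeca-4,8-dien-1-yne | CC(C)=CCC/C(C)=C/CC#C | intermediate
3 | lithium acetylide of 2 | CC(C)=CCC/C(C)=C/CC#C[Li] | intermediate
4 | lithium (4E)-5,9-dimethyldeca-4,8-dien-1-yn-1-olate | CC(C)=CCC/C(C)=C/CC#CO[Li] | intermediate
5 | (4E)-5,9-dimethyl-1-(triisopropylsilyloxy)deca-4,8-dien-1-yne | CC(C)=CCC/C(C)=C/CC#CO[Si](C(C)C)(C(C)C)C(C)C | intermediate
6 | methyl 3,5-dihydroxybenzoate | COC(=O)c1cc(O)cc(O)c1 | starting material
7 | methyl 3,5-bis(triisopropylsilyloxy)benzoate | COC(=O)c1cc(O[Si](C(C)C)(C(C)C)C(C)C)cc(O[Si](C(C)C)(C(C)C)C(C)C)c1 | intermediate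
8 | methyl 3-[3,5-bis(triisopropylsilyloxy)phenyl]-3-oxopropanoate | COC(=O)CC(=O)c1cc(O[Si](C(C)C)(C(C)C)C(C)C)cc(O[Si](C(C)C)(C(C)C)C(C)C)c1 | intermediate
9 | methyl (3R)-3-[3,5-bis(triisopropylsilyloxy)phenyl]-3-hydroxypropanoate | COC(=O)C[C@H](c1cc(O[Si](C(C)C)(C(C)C)C(C)C)cc(O[Si](C(C)C)(C(C)C)C(C)C)c1)O | intermediate
10 | 3-ethoxycyclobut-2-en-1-one | CCOC1=CC(=O)C1 | starting material
11 | cyclobutane-1,3-dione | O=C1CC(=O)C1 | intermediate
12 | methyl (3S)-3-[3,5-bis(triisopropylsilyloxy)phenyl]-3-[(3-oxocyclobut-1-en-1-yl)oxy]propanoate | COC(=O)C[C@@H](c1cc(O[Si](C(C)C)(C(C)C)C(C)C)cc(O[Si](C(C)C)(C(C)C)C(C)C)c1)OC1=CC(=O)C1 | intermediate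
13 | methyl (3S)-3-[3,5-bis(triisopropylsilyloxy)phenyl]-3-[(4-oxobuta-1,3-dien-2-yl)oxy]propanoate (vinylketene) | COC(=O)C[C@@H](c1cc(O[Si](C(C)C)(C(C)C)C(C)C)cc(O[Si](C(C)C)(C(C)C)C(C)C)c1)OC(=C)C=C=O | intermediate
14 | methyl (3S)-3-[3,5-bis(triisopropylsilyloxy)phenyl]-3-({1-[3-geranyl-4-oxo-2-(triisopropylsilyloxy)cyclobut-2-en-1-yl]ethenyl}oxy)propanoate (vinylcyclobutenone, either configuration at the ring CH) | CC(C)=CCC/C(C)=C/CC1=C(O[Si](C(C)C)(C(C)C)C(C)C)C(C(=C)O[C@@H](CC(=O)OC)c2cc(O[Si](C(C)C)(C(C)C)C(C)C)cc(O[Si](C(C)C)(C(C)C)C(C)C)c2)C1=O | intermediate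
15 | methyl (3S)-3-[3,5-bis(triisopropylsilyloxy)phenyl]-3-{[5-geranyl-6-oxo-4-(triisopropylsilyloxy)hexa-1,3,5-trien-2-yl]oxy}propanoate (dienylketene) | CC(C)=CCC/C(C)=C/CC(=C=O)C(O[Si](C(C)C)(C(C)C)C(C)C)=CC(=C)O[C@@H](CC(=O)OC)c1cc(O[Si](C(C)C)(C(C)C)C(C)C)cc(O[Si](C(C)C)(C(C)C)C(C)C)c1 | intermediate
16 | methyl (3S)-3-[3,5-bis(triisopropylsilyloxy)phenyl]-3-{[4-geranyl-5-oxo-3-(triisopropylsilyloxy)cyclohexa-1,3-dien-1-yl]oxy}propanoate (cyclohexadienone) | CC(C)=CCC/C(C)=C/CC1=C(O[Si](C(C)C)(C(C)C)C(C)C)C=C(O[C@@H](CC(=O)OC)c2cc(O[Si](C(C)C)(C(C)C)C(C)C)cc(O[Si](C(C)C)(C(C)C)C(C)C)c2)CC1=O | intermediate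
17 | methyl (3S)-3-[3,5-bis(triisopropylsilyloxy)phenyl]-3-[4-geranyl-3-hydroxy-5-(triisopropylsilyloxy)phenoxy]propanoate | CC(C)=CCC/C(C)=C/Cc1c(O)cc(O[C@@H](CC(=O)OC)c2cc(O[Si](C(C)C)(C(C)C)C(C)C)cc(O[Si](C(C)C)(C(C)C)C(C)C)c2)cc1O[Si](C(C)C)(C(C)C)C(C)C | intermediate
18 | methyl (3S)-3-[3,5-bis(triisopropylsilyloxy)phenyl]-3-[4-geranyl-3,5-bis(triisopropylsilyloxy)phenoxy]propanoate | CC(C)=CCC/C(C)=C/Cc1c(O[Si](C(C)C)(C(C)C)C(C)C)cc(O[C@@H](CC(=O)OC)c2cc(O[Si](C(C)C)(C(C)C)C(C)C)cc(O[Si](C(C)C)(C(C)C)C(C)C)c2)cc1O[Si](C(C)C)(C(C)C)C(C)C | intermediate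
19 | trimethylstannyl (3S)-3-[3,5-bis(triisopropylsilyloxy)phenyl]-3-[4-geranyl-3,5-bis(triisopropylsilyloxy)phenoxy]propanoate | CC(C)=CCC/C(C)=C/Cc1c(O[Si](C(C)C)(C(C)C)C(C)C)cc(O[C@@H](CC(=O)O[Sn](C)(C)C)c2cc(O[Si](C(C)C)(C(C)C)C(C)C)cc(O[Si](C(C)C)(C(C)C)C(C)C)c2)cc1O[Si](C(C)C)(C(C)C)C(C)C | intermediate
20 | (3S)-3-[3,5-bis(triisopropylsilyloxy)phenyl]-3-[4-geranyl-3,5-bis(triisopropylsilyloxy)phenoxy]propanoic acid | CC(C)=CCC/C(C)=C/Cc1c(O[Si](C(C)C)(C(C)C)C(C)C)cc(O[C@@H](CC(=O)O)c2cc(O[Si](C(C)C)(C(C)C)C(C)C)cc(O[Si](C(C)C)(C(C)C)C(C)C)c2)cc1O[Si](C(C)C)(C(C)C)C(C)C | intermediate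
21 | mixed anhydride of 20 with trifluoroacetic acid | CC(C)=CCC/C(C)=C/Cc1c(O[Si](C(C)C)(C(C)C)C(C)C)cc(O[C@@H](CC(=O)OC(=O)C(F)(F)F)c2cc(O[Si](C(C)C)(C(C)C)C(C)C)cc(O[Si](C(C)C)(C(C)C)C(C)C)c2)cc1O[Si](C(C)C)(C(C)C)C(C)C | intermediate
22 | (2S)-2-[3,5-bis(triisopropylsilyloxy)phenyl]-6-geranyl-5,7-bis(triisopropylsilyloxy)chroman-4-one | CC(C)=CCC/C(C)=C/Cc1c(O[Si](C(C)C)(C(C)C)C(C)C)cc2c(c1O[Si](C(C)C)(C(C)C)C(C)C)C(=O)C[C@@H](c1cc(O[Si](C(C)C)(C(C)C)C(C)C)cc(O[Si](C(C)C)(C(C)C)C(C)C)c1)O2 | intermediate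
23 | schizolaenone C, (2S)-2-(3,5-dihydroxyphenyl)-6-geranyl-5,7-dihydroxychroman-4-one | CC(C)=CCC/C(C)=C/Cc1c(O)cc2c(c1O)C(=O)C[C@@H](c1cc(O)cc(O)c1)O2 | target

**Count**
Total steps: 12. Longest linear sequence: 9 steps (steps 3, 4, 5, 7, 8, 9, 10, 11 and 12, from methyl 3,5-dihydroxybenzoate).

**Steps most likely to fail**

1. Step 8. The first ring opening of the vinylogous-ester cyclobutenone may be slow. At the temperature then required, rearrangement of the ynol silyl ether to a silylketene, beta-elimination of the cyclobutenolate towards the cinnamate, or capture of the vinylketene by the product phenol could take over. The fallback gives up the annulation, sets out from 1 and 9 and returns at 18. Phloroglucinol would be C-geranylated with 1 (DBU, THF) to 2-geranylphloroglucinol F1. Exhaustive silylation (TIPSCl, imidazole, DMF) would give 2-geranyl-1,3,5-tris(triisopropylsilyloxy)benzene F2. The silyl ether para to the geranyl group, the only one not shielded by an ortho substituent, would be cleaved with Cs2CO3 in wet DMF to 4-geranyl-3,5-bis(triisopropylsilyloxy)phenol F3. Mitsunobu etherification of F3 with hydroxy ester 9 (Ph3P, DIAD, toluene), with inversion, would give 18.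

2. Step 11. The trifluoroacetic acid released may start a cationic cyclisation of the geranyl chain, and acylation could also go astray onto ring B (five-membered closure) or stall at the hindered C4a. The fallback replaces acid-mediated acylation by buffered amide activation, sets out from 20 and returns at 22. Coupling with Me2NH (EDC·HCl, HOBt, CH2Cl2, 0 °C) would give (3S)-3-[3,5-bis(triisopropylsilyloxy)phenyl]-3-[4-geranyl-3,5-bis(triisopropylsilyloxy)phenoxy]-N,N-dimethylpropanamide F4. Treatment with Tf2O and 2-fluoropyridine (CH2Cl2, −78 to 0 °C) should close ring C in a Vilsmeier–Haack-type cyclisation to the cyclic iminium triflate, (2S)-2-[3,5-bis(triisopropylsilyloxy)phenyl]-6-geranyl-5,7-bis(triisopropylsilyloxy)chroman-4-ylidene(dimethyl)ammonium triflate F5. Aqueous NaHCO3 would hydrolyse F5 to 22.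

3. Step 7. The alkoxyphosphonium ion may eliminate to the cinnamate, or the betaine may attack the strained dione carbonyl, before O-alkylation occurs. The fallback forms the enol ether without breaking the C2–O bond, sets out from 8 and 10 and returns at 12. Hydrogenation of 8 with RuCl2[(R)-BINAP] (H2, MeOH, 50 °C) would give methyl (3S)-3-[3,5-bis(triisopropylsilyloxy)phenyl]-3-hydroxypropanoate F6. Acid-catalysed alkoxy exchange of F6 with 10 (pyridinium p-toluenesulfonate, toluene, 5 Å molecular sieves, rt to 40 °C, ethanol removed) would give 12 with retention.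

**Further compounds**
F1 | step 8 | 2-geranylphloroglucinol | CC(C)=CCC/C(C)=C/Cc1c(O)cc(O)cc1O
F2 | step 8 | 2-geranyl-1,3,5-tris(triisopropylsilyloxy)benzene | CC(C)=CCC/C(C)=C/Cc1c(O[Si](C(C)C)(C(C)C)C(C)C)cc(O[Si](C(C)C)(C(C)C)C(C)C)cc1O[Si](C(C)C)(C(C)C)C(C)C
F3 | step 8 | 4-geranyl-3,5-bis(triisopropylsilyloxy)phenol | CC(C)=CCC/C(C)=C/Cc1c(O[Si](C(C)C)(C(C)C)C(C)C)cc(O)cc1O[Si](C(C)C)(C(C)C)C(C)C
F4 | step 11 | (3S)-3-[3,5-bis(triisopropylsilyloxy)phenyl]-3-[4-geranyl-3,5-bis(triisopropylsilyloxy)phenoxy]-N,N-dimethylpropanamide | CC(C)=CCC/C(C)=C/Cc1c(O[Si](C(C)C)(C(C)C)C(C)C)cc(O[C@@H](CC(=O)N(C)C)c2cc(O[Si](C(C)C)(C(C)C)C(C)C)cc(O[Si](C(C)C)(C(C)C)C(C)C)c2)cc1O[Si](C(C)C)(C(C)C)C(C)C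
F5 | step 11 | (2S)-2-[3,5-bis(triisopropylsilyloxy)phenyl]-6-geranyl-5,7-bis(triisopropylsilyloxy)chroman-4-ylidene(dimethyl)ammonium triflate | CC(C)=CCC/C(C)=C/Cc1c(O[Si](C(C)C)(C(C)C)C(C)C)cc2c(c1O[Si](C(C)C)(C(C)C)C(C)C)C(=[N+](C)C)C[C@@H](c1cc(O[Si](C(C)C)(C(C)C)C(C)C)cc(O[Si](C(C)C)(C(C)C)C(C)C)c1)O2.[O-]S(=O)(=O)C(F)(F)F
F6 | step 7 | methyl (3S)-3-[3,5-bis(triisopropylsilyloxy)phenyl]-3-hydroxypropanoate | COC(=O)C[C@@H](c1cc(O[Si](C(C)C)(C(C)C)C(C)C)cc(O[Si](C(C)C)(C(C)C)C(C)C)c1)O
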